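The data are calculated on assumed constants.

Our unit is the decade, one step of the base-ten logarithm of the fraction of the charge still unreacted, and we work in it because the charges below move by powers.

| flask | starting material | second substrate | partner | free catalyst | remark | time |
|---|---|---|---|---|---|---|
| north-east | 0.50 M | 0.50 equiv | 1.1 equiv | 0.2 mol% | run made earlier |  |
| gamma | 1.0 M | 0.500 equiv | 1.10 equiv | 0.2 mol% |  | 6.0 h |
| delta | 1.0 M | 0.500 equiv | 1.10 equiv | 0.2 mol% |  | 18 h |
| epsilon | 1.0 M | 0.500 equiv | 1.10 equiv | 0.2 mol% |  | 54 h |

north-east run (percent of the starting material charged)

| time / min | target / % | catalyst intermediate A / % | starting material / % |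
|---|---|---|---|
| 8.00 | 0.4 | 0.3 | 99.9 |
| 15.0 | 0.7 | 0.3 | 98.0 |
| 25.0 | 0.7 | 0 | 98.7 |
| 40.0 | 1.7 | 0.1 | 99.1 |
| 60.0 | 2.2 | 0.5 | 97.2 |
| 120 | 4.7 | 0.1 | 96.2 |

(each reading ± 0.5 percentage points)

- the analysis behind the earlier runs scatters by 0.5 percentage points, standard deviation
- no earlier run changes the charge of free catalyst; that part of a forecast is a guess

1. which of these there is most of at the end, counted by the starting material in it, gamma (starting material / catalyst intermediate A / target)
2. which of these there is most of at the end, counted by the starting material in it, delta (starting material / catalyst intermediate A / target)
3. which of these there is most of at the end, counted by the starting material in it, epsilon (starting material / catalyst intermediate A / target)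
4. final amount of the leader among these, as a percentage of the starting material charged, in gamma
5. final amount of the leader among these, as a percentage of the starting material charged, in delta
6. final amount of the leader among these, as a percentage of the starting material charged, in epsilon

The north-east run is barely started, with target at 4.7% after 120 min. That reading gives a fall rate, the decades of starting material lost per hour, a pseudo-first-order rate in base ten, of 0.0105 h⁻¹, and it carries the scatter of 0.5 percentage points.

Gamma doubles every concentration, catalyst included. If the rate is first order in catalyst and indifferent to the substrates, the fall rate stays as it was, and gamma keeps 86.6% at 6.0 h; this is our bound from above. If it is also first order in starting material and in partner, the fall rate grows by the square of the doubling, and 56.1% is left.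

That lower bound can be tightened. Partner falls as target forms, one for one on our assumption, so its mean level over gamma is 0.801 of its charge, and the bound rises to 63.0%. We commit to the middle in logarithms, one power of the doubling, which leaves 74.9%. The end sample of gamma gives a fall rate averaged over its 6.0 h, so we hold it against this bracket as an average and not as a measured power.

The forecast gives starting material in gamma at 82% (73% to 88%), inside our bracket though above our middle, and its high end passes our upper bound. For delta it gives starting material at 58%, for epsilon target at 50%, and it warns that “the catalyst order is itself a guess”.

    starting material + free catalyst ⇌ catalyst intermediate A (K = 0.600 M⁻¹, k = 100 M⁻¹ h⁻¹)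
    partner + catalyst intermediate A → free catalyst + target (k = 150 M⁻¹ h⁻¹)
    second substrate + free catalyst ⇌ catalyst intermediate B (K = 2.30 M⁻¹, k = 120 M⁻¹ h⁻¹)
    partner + catalyst intermediate B → free catalyst + second product (k = 180 M⁻¹ h⁻¹)
    second substrate + catalyst intermediate A → spent catalyst (k = 0.860 M⁻¹ h⁻¹)

Starting material leads gamma at 75.6% and delta at 57.9%, while target leads epsilon at 55.6%. Gamma's figure lies 0.70 points from our middle, a fall rate of 0.0202 h⁻¹, twice the north-east value. A neighbouring flask differs from gamma by its free catalyst, 0.8 mol% against 0.2 mol%. Multiplying gamma's fall rate by that ratio leaves 32.7% at 6.0 h. The neighbouring flask keeps 46.2%, which is 2.77 times gamma's decades, and target leads it at 53.5%.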